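**Structure check.** The target SMILES is a 2-aryl-3-(hydroxymethyl)-4-(arylmethyl)tetrahydrofuran. Working through the CIP descriptors and the ring geometry gives C7 = S, C8 = R, C8' = R, with aryl/CH2OH trans (7,8-trans) and CH2OH/ArCH2 cis (8,8'-cis). The 8,8'-cis ring is the same (R,R) arrangement found in trans-dibenzylbutyrolactones and secoisolariciresinol.

**Assumptions.** Allyl is used as the phenol protecting group. This keeps the benzylic C7–O bond safe at the end, because no hydrogenolysis is needed. The C7 epimers formed in the aldol are deliberately left uncontrolled and are converged in step 9.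

## Retrosynthesis
1. Remove the two phenol allyl groups last (Pd(0)).
2. Form the THF ring last by acid-mediated SN1 cyclodehydration of a 7-hydroxy-secoisolariciresinol-type triol. The benzylic C7 ionises reversibly and C9'-OH closes the 5-ring, so C7 ends up thermodynamically trans to C8.
3. The triol comes from LiAlH4 reduction of the trans-aldol adduct of lactone 11 with aldehyde 3. The lactone enolate reacts anti to the 4-arylmethyl group, which sets C8 relative to C8'.
4. Lactone 11 comes from an Evans alkylation (sets C8') with tert-butyl bromoacetate, followed by imide reduction and lactonisation.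
5. Order of construction: lactone ring (step 6), then the C7–C8 bond (step 7), then the THF ring (step 9).

## Route

**Step 1**
Reactants: 1 syringaldehyde; 2 allyl bromide
Product: 3 4-(allyloxy)-3,5-dimethoxybenzaldehyde
Conditions: K2CO3, DMF, 60 °C
Reagents that add atoms: allyl bromide, C=CCBr (compound 2)
Why: Williamson O-allylation of the phenol. The aldehyde is untouched and is used again in step 7.

**Step 2**
Reactants: 3; 4 Meldrum's acid
Product: 5 3-[4-(allyloxy)-3,5-dimethoxyphenyl]propanoic acid
Conditions: HCO2H–Et3N (5:2), DMF, 100 °C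
Reagents that add atoms: Meldrum's acid, CC1(C)OC(=O)CC(=O)O1 (compound 4), which supplies CH2CO2H
Why: Reductive Knoevenagel reaction. Condensation gives the arylidene Meldrum's acid, formate reduces the C=C, and decarboxylation gives the 3-arylpropanoic acid. No stereocentre is formed.

**Step 3**
Reactants: 5; 6 (S)-4-benzyloxazolidin-2-one
Product: 7 (S)-4-benzyl-3-{3-[4-(allyloxy)-3,5-dimethoxyphenyl]propanoyl}oxazolidin-2-one
Conditions: PivCl, Et3N, THF, −20 °C; then 6, LiCl, rt
Reagents that add atoms: (S)-4-benzyloxazolidin-2-one, O=C1N[C@@H](Cc2ccccc2)CO1 (compound 6). PivCl and Et3N leave no atoms in the product.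
Why: Acylation through the mixed pivalic anhydride installs the Evans auxiliary.

**Step 4**
Reactants: 7; 8 tert-butyl bromoacetate
Product: 9 (S)-4-benzyl-3-{(R)-2-[(4-allyloxy-3,5-dimethoxyphenyl)methyl]-4-tert-butoxy-4-oxobutanoyl}oxazolidin-2-one
Conditions: NaHMDS, THF, −78 °C; then 8, −78 → −40 °C
Reagents that add atoms: tert-butyl bromoacetate, CC(C)(C)OC(=O)CBr (compound 8)
Why: Evans asymmetric alkylation. The chelated Z-sodium enolate is alkylated on the face opposite the benzyl group of the (S)-auxiliary, giving (R) at C8'.

**Step 5**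
Reactants: 9
Product: 10 tert-butyl (R)-3-[(4-allyloxy-3,5-dimethoxyphenyl)methyl]-4-hydroxybutanoate (auxiliary 6 is recovered)
Conditions: LiBH4, H2O (1 equiv), Et2O, 0 °C
Reagents that add atoms: none
Why: Hydride reduction of the more electrophilic imide to the primary alcohol. The tert-butyl ester, aryl allyl ether and C8' stereocentre are unaffected.

**Step 6**
Reactants: 10
Product: 11 (R)-4-[(4-allyloxy-3,5-dimethoxyphenyl)methyl]dihydrofuran-2(3H)-one
Conditions: TFA, CH2Cl2, rt
Reagents that add atoms: none
Why: TFA cleaves the tert-butyl ester (isobutene is lost) and the γ-hydroxy acid lactonises. The stereocentre is not involved.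

**Step 7**
Reactants: 11; 3
Product: 12 trans-3-[hydroxy(aryl)methyl]-4-(arylmethyl)butyrolactone, (4R) lactone, as a mixture of C7 epimers (aryl = 4-allyloxy-3,5-dimethoxyphenyl)
Conditions: LiHMDS, THF, −78 °C; then 3; quench with NH4Cl at −78 °C
Reagents that add atoms: aldehyde 3, C=CCOc1c(OC)cc(C=O)cc1OC (supplied as a reactant)
Why: Lactone-enolate aldol. The aldehyde attacks anti to the 4-arylmethyl group, so C8 is trans to the C8' substituent (the (R,R)-matairesinol-type arrangement). C7 is not controlled and is set in step 9.

**Step 8**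
Reactants: 12
Product: 13 triol: (2R,3R)-2,3-bis-substituted 1-aryl-2,3-bis(hydroxymethyl)-4-arylbutan-1-ol, C7 epimeric mixture
Conditions: LiAlH4, THF, 0 °C
Reagents that add atoms: none
Why: Hydride reduction of the lactone to the diol, with C7-OH retained. The allyl ethers survive and C8/C8' are not epimerisable.

**Step 9**
Reactants: 13
Product: 14 (7S,8R,8'R)-4,4'-di-O-allyl-5,5'-dimethoxylariciresinol
Conditions: TsOH·H2O (10 mol %), CH2Cl2 (0.02 M), 0 °C → rt
Reagents that add atoms: none (water is lost)
Why: Acid-catalysed SN1 cyclodehydration. The electron-rich benzylic C7 ionises reversibly and C9'-OH closes the 5-membered ring. C9-OH cannot form a 5-ring onto C7. Equilibration funnels both C7 epimers to the 2,3-trans isomer, which places the aryl anti to both ring substituents (the all-cis isomer is strained). No bond to C8 or C8' is broken.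

**Step 10**
Reactants: 14
Product: 15 (+)-(7S,8R,8'R)-5,5'-dimethoxylariciresinol
Conditions: Pd(PPh3)4 (5 mol %), K2CO3, MeOH, rt
Reagents that add atoms: none
Why: Tsuji–Trost O-deallylation, with the π-allyl-Pd captured by methoxide. The benzylic THF C–O bonds and all stereocentres are untouched.

## Compound list
1 | syringaldehyde | COc1cc(C=O)cc(OC)c1O | starting material
2 | allyl bromide | C=CCBr | starting material
3 | 4-(allyloxy)-3,5-dimethoxybenzaldehyde | C=CCOc1c(OC)cc(C=O)cc1OC | intermediate
4 | Meldrum's acid | CC1(C)OC(=O)CC(=O)O1 | starting material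
5 | 3-[4-(allyloxy)-3,5-dimethoxyphenyl]propanoic acid | C=CCOc1c(OC)cc(CCC(=O)O)cc1OC | intermediate
6 | (S)-4-benzyloxazolidin-2-one | O=C1N[C@@H](Cc2ccccc2)CO1 | starting material
7 | (S)-4-benzyl-3-{3-[4-(allyloxy)-3,5-dimethoxyphenyl]propanoyl}oxazolidin-2-one | C=CCOc1c(OC)cc(CCC(=O)N2[C@@H](Cc3ccccc3)COC2=O)cc1OC | intermediate
8 | tert-butyl bromoacetate | CC(C)(C)OC(=O)CBr | starting material
9 | alkylated imide (8'R) | CC(C)(C)OC(=O)C[C@@H](Cc1cc(OC)c(OCC=C)c(OC)c1)C(=O)N1[C@@H](Cc2ccccc2)COC1=O | intermediate
10 | tert-butyl (R)-3-[(4-allyloxy-3,5-dimethoxyphenyl)methyl]-4-hydroxybutanoate | CC(C)(C)OC(=O)C[C@@H](Cc1cc(OC)c(OCC=C)c(OC)c1)CO | intermediate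
11 | (R)-4-[(4-allyloxy-3,5-dimethoxyphenyl)methyl]dihydrofuran-2(3H)-one | O=C1C[C@@H](Cc2cc(OC)c(OCC=C)c(OC)c2)CO1 | intermediate
12 | trans-hydroxy lactone (C7 epimeric mixture, C7 not specified) | O=C1OC[C@H](Cc2cc(OC)c(OCC=C)c(OC)c2)[C@H]1C(O)c1cc(OC)c(OCC=C)c(OC)c1 | intermediate
13 | triol (C7 epimeric mixture, C7 not specified) | OC[C@H](Cc1cc(OC)c(OCC=C)c(OC)c1)[C@H](CO)C(O)c1cc(OC)c(OCC=C)c(OC)c1 | intermediate
14 | 4,4'-di-O-allyl-5,5'-dimethoxylariciresinol | COc1cc(C[C@H]2CO[C@H](c3cc(OC)c(OCC=C)c(OC)c3)[C@H]2CO)cc(OC)c1OCC=C | intermediate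
15 | (+)-(7S,8R,8'R)-5,5'-dimethoxylariciresinol | COc1cc(C[C@H]2CO[C@H](c3cc(OC)c(O)c(OC)c3)[C@H]2CO)cc(OC)c1O | target

**Total step count:** 10. **Longest linear sequence:** 10 steps (1→3→5→7→9→10→11→12→13→14→15, via steps 1–10; aldehyde 3 is made once and reused in step 7).

## Three steps most likely to fail
1. **Step 9 (cyclodehydration).** Risks are a poor 7,8-trans ratio, Friedel–Crafts closure onto the other syringyl ring to give an aryltetralin, and E1 elimination.
   - Fallback: set C7 stereochemically instead of thermodynamically. Convert 11 to the C9 N-acyl oxazolidinone with a C9'-OTBS group. Run an Evans syn-aldol with 3, which gives 7,8-trans after ring closure with C7–O retained. Remove the auxiliary, then close the ring by SN2 at the primary C9' (tosylate and base, or Mitsunobu).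
2. **Step 4 (alkylation with tert-butyl bromoacetate).** Yield or diastereoselectivity may be modest because of enolate decomposition and the poor electrophile.
   - Fallback: use asymmetric hydrogenation. Make the Stobbe half-ester from aldehyde 3 and a succinate diester, hydrogenate it with a chiral Rh or Ru bisphosphine catalyst to set C8', then reduce and lactonise to 11.
3. **Step 7 (lactone aldol).** The adduct can dehydrate or undergo retro-aldol during workup, and the yield may be low.
   - Fallback: C-acylate the lactone enolate with the Weinreb amide of 4-allyloxy-3,5-dimethoxybenzoic acid to give the 2-aroyl lactone, then reduce the ketone (NaBH4 or Zn(BH4)2) to give 12. The C8 centre re-equilibrates trans and C7 is converged later in step 9.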